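**Strategy.** Gardenin A is disconnected at O1–C2 and then at C2–C3 and C4–O of ring C. The C2–C3–C4 chain between rings B and A is oxygenated at both ends (O1 on C2, the carbonyl oxygen on C4); a 3,5-diarylisoxazole stores exactly this pattern, with nitrogen as a leaving group on C2. One nitrile oxide–alkyne [3+2] cycloaddition forms C2–C3 and C4–O and closes the isoxazole. Its alkyne partner is a fully substituted ring A: an ethynyl group flanked by two MOM-protected oxygens (the future O1 and 5-OH, equivalent by symmetry) and the C6–C8 methoxyls. N–O hydrogenolysis and acid then unveil the pyranone.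

Key step: step 8

Remark on the chemistry: the two oxygens ortho to the alkyne are carried as methoxymethyl ethers, not benzyl ethers, because two OMOM groups direct lithiation cleanly to the single free ring position (benzyl ethers risk benzylic lithiation and Wittig rearrangement) and the acid that closes ring C also removes them.

**Route**

Step 1
Reactants: 1 2,3,4-trimethoxybenzaldehyde
Product: 2 5-bromo-2,3,4-trimethoxybenzaldehyde
Conditions: NBS, DMF, rt
Reagents that add atoms: N-bromosuccinimide, O=C1CCC(=O)N1Br
Why: Electrophilic aromatic bromination; C5 is para to the 2-OMe, ortho to the 4-OMe and meta to the formyl group, so all directing effects converge there, whereas C6 is ortho to the deactivating CHO.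

Step 2
Reactants: 2 5-bromo-2,3,4-trimethoxybenzaldehyde
Product: 4 5-bromo-2,3,4-trimethoxyphenol, via formate ester 3 (not isolated)
Conditions: mCPBA, CH2Cl2, 0 °C → rt; then NaOH, MeOH/H2O, rt; aq. HCl work-up
Reagents that add atoms: meta-chloroperoxybenzoic acid, O=C(OO)c1cccc(Cl)c1
Why: Dakin-type Baeyer–Villiger oxidation, in which the electron-rich aryl group (ortho and para methoxyls) migrates in the Criegee intermediate to give the aryl formate, which is saponified in the same flask while the aryl bromide and methyl ethers stay inert.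

Step 3
Reactants: 4 5-bromo-2,3,4-trimethoxyphenol
Product: 5 4,5,6-trimethoxybenzene-1,3-diol
Conditions: CuI (10 mol %), 8-hydroxyquinoline (20 mol %), KOH, DMSO/t-BuOH/H2O, 120 °C, Ar; then cold aq. HCl; crude product used directly
Reagents that add atoms: potassium hydroxide, [K+].[OH-]
Why: Ullmann-type copper-catalysed hydroxylation of an aryl bromide by hydroxide should replace Br at C5 by OH without touching the methyl ethers, the water-rich medium disfavouring diaryl ether formation and the inert atmosphere protecting the electron-rich resorcinolate.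

Step 4
Reactants: 5 4,5,6-trimethoxybenzene-1,3-diol
Product: 6 1,2,3-trimethoxy-4,6-bis(methoxymethoxy)benzene
Conditions: MOMCl, iPr2NEt, CH2Cl2, 0 °C → rt
Reagents that add atoms: chloromethyl methyl ether, COCCl
Why: Base-mediated O-alkylation of both phenols with MOMCl (Williamson-type acetal formation) should give a symmetric, oxidation-stable bis-acetal.

Step 5
Reactants: 6 1,2,3-trimethoxy-4,6-bis(methoxymethoxy)benzene
Product: 8 3,4,5-trimethoxy-2,6-bis(methoxymethoxy)benzaldehyde, via aryllithium 7 (not isolated)
Conditions: n-BuLi, TMEDA, THF, 0 °C; DMF, 0 °C → rt; H2O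
Reagents that add atoms: N,N-dimethylformamide, CN(C)C=O
Why: Directed ortho-metalation, since the only ring hydrogen sits between two OMOM groups that cooperatively direct and stabilise lithiation, followed by formylation of the aryllithium with DMF (Bouveault-type formylation).

Step 6
Reactants: 8 3,4,5-trimethoxy-2,6-bis(methoxymethoxy)benzaldehyde; 9 dimethyl (1-diazo-2-oxopropyl)phosphonate
Product: 11 2-ethynyl-4,5,6-trimethoxy-1,3-bis(methoxymethoxy)benzene, via dimethyl (diazomethyl)phosphonate 10 (not isolated)
Conditions: K2CO3, MeOH, rt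
Reagents that add atoms: dimethyl (1-diazo-2-oxopropyl)phosphonate (compound 9), CC(=O)C(=[N+]=[N-])P(=O)(OC)OC
Why: Ohira–Bestmann modification of the Seyferth–Gilbert homologation, in which methanolysis of 9 releases the diazomethylphosphonate anion that olefinates the aldehyde and loses N2 with a 1,2-hydride shift to the terminal alkyne under mild base that leaves the MOM acetals intact.

Step 7
Reactants: 12 3,4,5-trimethoxybenzaldehyde
Product: 13 (E)-3,4,5-trimethoxybenzaldehyde oxime
Conditions: NH2OH·HCl, NaOAc, EtOH/H2O, rt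
Reagents that add atoms: hydroxylamine hydrochloride, Cl.NO
Why: Condensation of the aldehyde with hydroxylamine (oxime formation) should give the thermodynamically preferred E-oxime.

Step 8
Reactants: 11 2-ethynyl-4,5,6-trimethoxy-1,3-bis(methoxymethoxy)benzene; 13 (E)-3,4,5-trimethoxybenzaldehyde oxime
Product: 16 5-[3,4,5-trimethoxy-2,6-bis(methoxymethoxy)phenyl]-3-(3,4,5-trimethoxyphenyl)isoxazole, via hydroximoyl chloride 14 (not isolated), via 3,4,5-trimethoxybenzonitrile oxide 15 (not isolated)
Conditions: 13 (1.5 equiv), NCS, DMF, rt; then 11, Et3N (slow addition), rt → 40 °C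
Reagents that add atoms: none
Why: Et3N dehydrochlorinates hydroximoyl chloride 14 to nitrile oxide 15, which adds to the terminal alkyne of 11 in a concerted, asynchronous thermal [3+2] cycloaddition (Huisgen nitrile oxide–alkyne cycloaddition, the standard route to 3,5-diarylisoxazoles). The isoxazole ring is closed intermolecularly by this 4π + 2π cycloaddition, both new σ-bonds forming in one transition state: nitrile oxide carbon to the alkyne CH (future C2–C3) and nitrile oxide oxygen to the aryl-bearing alkyne carbon (future C4–O); the adduct is aromatic as formed. No stereocentre is created. The step needs regioselectivity for the 3,5- over the 3,4-diaryl isomer, secured because the aryl-bearing dipole carbon bonds to the unhindered terminal carbon (larger frontier-orbital coefficient, least steric demand) while only the small oxygen terminus approaches the carbon shielded by the two ortho OMOM groups. It also needs cycloaddition to outrun furoxan formation, secured by slow base addition and an excess of 13; NCS is consumed before 11 is added and ring A has no free position, and the MOM acetals are stable to the amine-buffered medium.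

Step 9
Reactants: 16 5-[3,4,5-trimethoxy-2,6-bis(methoxymethoxy)phenyl]-3-(3,4,5-trimethoxyphenyl)isoxazole
Product: 17 (Z)-3-amino-1-[3,4,5-trimethoxy-2,6-bis(methoxymethoxy)phenyl]-3-(3,4,5-trimethoxyphenyl)prop-2-en-1-one
Conditions: H2 (1 atm), Raney Ni, EtOH/THF, rt
Reagents that add atoms: none
Why: Catalytic hydrogenolysis of the weak isoxazole N–O bond (reductive isoxazole ring opening) should give the vinylogous amide, held Z by the N–H···O=C hydrogen bond, while the enaminone C=C, aryl ethers and MOM acetals are not reduced under these mild conditions.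

Step 10
Reactants: 17 (Z)-3-amino-1-[3,4,5-trimethoxy-2,6-bis(methoxymethoxy)phenyl]-3-(3,4,5-trimethoxyphenyl)prop-2-en-1-one
Product: 19 Gardenin A (5-hydroxy-6,7,8-trimethoxy-2-(3,4,5-trimethoxyphenyl)-4H-chromen-4-one), via dihydroxy enaminone 18 (not isolated)
Conditions: conc. HCl, MeOH, 60 °C
Reagents that add atoms: none
Why: Acid-catalysed MOM acetal exchange frees the two equivalent phenols, and either one adds to the protonated enaminone carbon C2 and expels ammonia (addition–elimination, enaminone-to-chromone cyclisation) to close ring C, leaving the other phenol as the chelated 5-OH.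

**Compound list**

1 | 2,3,4-trimethoxybenzaldehyde | COc1ccc(C=O)c(OC)c1OC | starting material
2 | 5-bromo-2,3,4-trimethoxybenzaldehyde | O=Cc1cc(Br)c(OC)c(OC)c1OC | intermediate
3 | 5-bromo-2,3,4-trimethoxyphenyl formate | O=COc1cc(Br)c(OC)c(OC)c1OC | intermediate
4 | 5-bromo-2,3,4-trimethoxyphenol | Oc1cc(Br)c(OC)c(OC)c1OC | intermediate
5 | 4,5,6-trimethoxybenzene-1,3-diol | Oc1cc(O)c(OC)c(OC)c1OC | intermediate
6 | 1,2,3-trimethoxy-4,6-bis(methoxymethoxy)benzene | COCOc1cc(OCOC)c(OC)c(OC)c1OC | intermediate
7 | [3,4,5-trimethoxy-2,6-bis(methoxymethoxy)phenyl]lithium | [Li]c1c(OCOC)c(OC)c(OC)c(OC)c1OCOC | intermediate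
8 | 3,4,5-trimethoxy-2,6-bis(methoxymethoxy)benzaldehyde | O=Cc1c(OCOC)c(OC)c(OC)c(OC)c1OCOC | intermediate
9 | dimethyl (1-diazo-2-oxopropyl)phosphonate | CC(=O)C(=[N+]=[N-])P(=O)(OC)OC | starting material
10 | dimethyl (diazomethyl)phosphonate | [N-]=[N+]=CP(=O)(OC)OC | intermediate
11 | 2-ethynyl-4,5,6-trimethoxy-1,3-bis(methoxymethoxy)benzene | C#Cc1c(OCOC)c(OC)c(OC)c(OC)c1OCOC | intermediate
12 | 3,4,5-trimethoxybenzaldehyde | COc1cc(C=O)cc(OC)c1OC | starting material
13 | (E)-3,4,5-trimethoxybenzaldehyde oxime | O/N=C/c1cc(OC)c(OC)c(OC)c1 | intermediate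
14 | (Z)-N-hydroxy-3,4,5-trimethoxybenzimidoyl chloride | O/N=C(\Cl)c1cc(OC)c(OC)c(OC)c1 | intermediate
15 | 3,4,5-trimethoxybenzonitrile oxide | COc1cc(C#[N+][O-])cc(OC)c1OC | intermediate
16 | 5-[3,4,5-trimethoxy-2,6-bis(methoxymethoxy)phenyl]-3-(3,4,5-trimethoxyphenyl)isoxazole | COc1cc(-c2cc(-c3c(OCOC)c(OC)c(OC)c(OC)c3OCOC)on2)cc(OC)c1OC | intermediate
17 | (Z)-3-amino-1-[3,4,5-trimethoxy-2,6-bis(methoxymethoxy)phenyl]-3-(3,4,5-trimethoxyphenyl)prop-2-en-1-one | N/C(c1cc(OC)c(OC)c(OC)c1)=C\C(=O)c1c(OCOC)c(OC)c(OC)c(OC)c1OCOC | intermediate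
18 | (Z)-3-amino-1-(2,6-dihydroxy-3,4,5-trimethoxyphenyl)-3-(3,4,5-trimethoxyphenyl)prop-2-en-1-one | N/C(c1cc(OC)c(OC)c(OC)c1)=C\C(=O)c1c(O)c(OC)c(OC)c(OC)c1O | intermediate
19 | Gardenin A, 5-hydroxy-6,7,8-trimethoxy-2-(3,4,5-trimethoxyphenyl)-4H-chromen-4-one | COc1cc(-c2cc(=O)c3c(O)c(OC)c(OC)c(OC)c3o2)cc(OC)c1OC | target

**Step count**

Total steps: 10. Longest linear sequence: 9 steps (steps 1–6, 8, 9, 10); step 7 is the one-step side branch.

**Steps most likely to fail**

1. Step 8. Dimerisation of the nitrile oxide to the furoxan may outrun cycloaddition to the hindered, electron-rich alkyne, and the trimethoxyphenyl ring of the oxime may be chlorinated during hydroximoyl chloride formation. The fallback leaves the cycloaddition and reaches the same enaminone by carbonyl addition, oxidation and aza-Michael addition. It sets out from 8 and 12. Aldehyde 12 is homologated with 9 (K2CO3, MeOH) to 5-ethynyl-1,2,3-trimethoxybenzene F1. Its lithium acetylide (n-BuLi, THF, −78 °C) is added to aldehyde 8 to give racemic 1-[3,4,5-trimethoxy-2,6-bis(methoxymethoxy)phenyl]-3-(3,4,5-trimethoxyphenyl)prop-2-yn-1-ol F2. MnO2 in CH2Cl2 should oxidise this to 1-[3,4,5-trimethoxy-2,6-bis(methoxymethoxy)phenyl]-3-(3,4,5-trimethoxyphenyl)prop-2-yn-1-one F3. Conjugate addition of NH3 (MeOH, rt) to the ynone places nitrogen on the ring B carbon and comes back to the route at enaminone 17, ahead of step 10.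

2. Step 3. The electron-rich resorcinolate may be oxidised under hot alkali, and the bromophenoxide may arylate itself to diaryl ethers. The fallback replaces the metal-catalysed C–O coupling by lithiation, borylation and oxidation on a protected substrate. It sets out from 4, which is protected (MOMCl, iPr2NEt, CH2Cl2) as 1-bromo-2,3,4-trimethoxy-5-(methoxymethoxy)benzene F4. Lithium–bromine exchange (n-BuLi, THF, −78 °C) and trapping with B(OMe)3 should give dimethyl [2,3,4-trimethoxy-5-(methoxymethoxy)phenyl]boronate F5. This is oxidised in the same flask (H2O2, NaOH, 0 °C) to 2,3,4-trimethoxy-5-(methoxymethoxy)phenol F6. A second MOM protection (MOMCl, iPr2NEt) comes back to the route at 6.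

3. Step 6. Addition of the diazophosphonate anion to the di-ortho-substituted, electron-rich aldehyde may be slow, so that the reagent decomposes before olefination. The fallback is a Corey–Fuchs sequence setting out from 8. CBr4 and PPh3 (CH2Cl2, 0 °C) should give 1-(2,2-dibromoethenyl)-3,4,5-trimethoxy-2,6-bis(methoxymethoxy)benzene F7. Treatment with n-BuLi (2 equiv, THF, −78 °C, then H2O) effects bromine–lithium exchange and rearrangement of the carbenoid, and comes back to the route at alkyne 11.

**Further compounds**

F1 | step 8 | 5-ethynyl-1,2,3-trimethoxybenzene | C#Cc1cc(OC)c(OC)c(OC)c1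
F2 | step 8 | rac-1-[3,4,5-trimethoxy-2,6-bis(methoxymethoxy)phenyl]-3-(3,4,5-trimethoxyphenyl)prop-2-yn-1-ol | OC(C#Cc1cc(OC)c(OC)c(OC)c1)c1c(OCOC)c(OC)c(OC)c(OC)c1OCOC
F3 | step 8 | 1-[3,4,5-trimethoxy-2,6-bis(methoxymethoxy)phenyl]-3-(3,4,5-trimethoxyphenyl)prop-2-yn-1-one | O=C(C#Cc1cc(OC)c(OC)c(OC)c1)c1c(OCOC)c(OC)c(OC)c(OC)c1OCOC
F4 | step 3 | 1-bromo-2,3,4-trimethoxy-5-(methoxymethoxy)benzene | COCOc1cc(Br)c(OC)c(OC)c1OC
F5 | step 3 | dimethyl [2,3,4-trimethoxy-5-(methoxymethoxy)phenyl]boronate | COCOc1cc(B(OC)OC)c(OC)c(OC)c1OC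
F6 | step 3 | 2,3,4-trimethoxy-5-(methoxymethoxy)phenol | COCOc1cc(O)c(OC)c(OC)c1OC
F7 | step 6 | 1-(2,2-dibromoethenyl)-3,4,5-trimethoxy-2,6-bis(methoxymethoxy)benzene | BrC(Br)=Cc1c(OCOC)c(OC)c(OC)c(OC)c1OCOC
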